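## Structural features

Compound 16 is a flavone: a carbocyclic ring A (C4a, C5, C6, C7, C8, C8a) fused to a 4-pyranone ring C (O1, C2, C3, C4, C4a, C8a), with an unsubstituted phenyl ring B on C2 and free hydroxyl groups on C5 and C7. An N-methylpiperidine ring (N1', C2'–C6') is attached through C2' to C8, the ring A carbon that lies between C7–OH and C8a–O1. C2' is the only stereocentre (R); no second stereocentre stands next to it, so its configuration cannot be relayed and has to be set absolutely. C2' is benzylic, bonded to nitrogen, and ortho, ortho and para to three ring oxygens; once the nitrogen is protonated or bound to a Lewis acid, the C2'–N1' bond can ionise (ortho-quinone methide or benzylic cation, retro-Mannich direction), which racemises C2' or opens the piperidine. Further weak points are the 5-hydroxyflavone, which in hot protic acid can open and reclose through the other ortho oxygen and so move the substituent from C8 to C6 (Wessely–Moser rearrangement), the basic tertiary amine, which deactivates late-metal catalysts, and the oxidation-prone phloroglucinol pattern. The flavone itself is routine; the real difficulty is to create C2' as one enantiomer on a 2,4,6-trioxygenated benzene ring, to keep it through the acidic steps that build ring C, and to place the heterocycle on C8 and not on C6. The key step uses the fact that the piperidine ring N1'–C2'–C3'–C4'–C5'–C6' can be opened at C3'–C4', a bond that does not touch C2': C2' with its N1' and C3' neighbours is made first in an open chain, and the ring is closed afterwards between a vinyl group on C2' and a but-3-enyl group on N1'.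

## Logic of the disconnections

16 ⇒ 15. The two O–CH3 bonds on O5 and O7 are cut. Both oxygens are ortho or para to C8; as free phenols they would make C2'–N1' of every earlier intermediate far easier to ionise and would compete in the acylation chemistry, whereas as methyl ethers they are inert and already present in 1. The gain is an intermediate without acidic groups next to the amine. The forward step must cleave the ethers with a Lewis acid at or below room temperature, because hot protic acid would invite loss of configuration at C2' and the C8-to-C6 switch of a 5-hydroxyflavone.

15 ⇒ 12 + 13 (through 14). Ring C is opened at O1–C2 and C2–C3. This is the standard retron of a flavone, an ortho-hydroxyaryl methyl ketone plus a benzoyl unit, and it removes ring B and ring C in one operation. The only free hydroxyl of 12 is the one flanked by the acetyl group and C8, so the ring can close in one direction only. The forward step must acylate the methyl ketone at carbon in the presence of a phenoxide and a tertiary amine, then dehydrate under acid mild enough for C2'.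

12 ⇒ 11. The aryl–carbonyl bond C4a–C4 is cut and the acetyl group is placed on the neighbouring oxygen. The reason is positional control without an extra reagent: an acyl group delivered from that oxygen can reach only the one free ortho carbon. The gain is an arene whose only carbon substituent is the heterocycle. The demand is severe: an acyl shift under a Lewis acid on the ring in which C2'–N1' ionises most easily, so the lowest workable temperature has to be found.

11 ⇒ 10. C3'–C4' is desaturated to create the retron for olefin metathesis. Nothing is simplified yet. The forward step must add hydrogen to the ring alkene without hydrogenolysis of the allylic, benzylic C2'–N1' bond and without moving the double bond to C2'.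

10 ⇒ 7. The piperidine is opened at C3'=C4'. This is the one ring bond that involves neither nitrogen nor C2', so the stereocentre and both of its ring bonds can be in place before the ring exists. The cut turns a heterocycle into an open-chain tertiary amine with two terminal alkenes. The forward metathesis must run next to a basic nitrogen (hence on the ammonium salt), must not let ruthenium hydrides move either double bond, and must not ionise the protonated C2'–N1' bond.

7 ⇒ 5 + 6. The O–acyl bond of the aryl acetate is cut. The free ortho-phenol of 5 is what makes C2' labile towards acid; as an ester the oxygen is a much weaker donor. The acetyl group is not wasted, because it becomes C4 and C3 of the flavone two steps later. There is no gain in simplicity and the cost is one step. The forward acylation must be fast and mild and follow directly on the making of 5.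

5 ⇒ 1 + 2 + 3. Both bonds made at the stereocentre, C2'–N1' and C2'–C3', are cut at once. A three-component borono-Mannich reaction forms them from an aldehyde, a secondary amine and a vinylboron reagent; the ortho-hydroxyl of 1 (the future O1) brings boron to the iminium carbon, and 2 already holds the N-methyl group and C4'–C6' with the second alkene. The gain is maximal: three achiral, purchasable components. The demand is enantiofacial control at an iminium flanked by a hydroxyl and a methoxy group, which calls for a chiral diol catalyst and a boronic ester that can exchange with it.

## Other disconnections considered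

Alternative 1: Ring A is taken apart. Forward, the bonds C8–C2', C5–C6, C7–C8 and C4a–C5 are formed from the diazo ketone A2 (made from N-Boc-(R)-pipecolic acid A1; its diazo carbon sits between the pipecolyl carbonyl and C2 of a phenyl-bearing pyranone ring) and ethoxyacetylene A3.
- Key step: irradiation of A2 should cause a Wolff rearrangement in which C2' migrates with retention. The ketene adds A3 in a [2+2] cycloaddition, and on heating the cyclobutenone opens (4π) and the dienylketene closes (6π) onto the pyranone to give the phenol A4.
- In favour: C2' is bought, not made. Nitrogen stays a carbamate, so C2'–N1' is a poor leaving group, and the ring A oxygens do not exist until the key step. On configurational safety during ring construction this plan is better than the chosen one. C8 substitution and the O5/O7 pattern are fixed by construction, so no Fries regiochemistry is needed, which is also better.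
- Against: in A2, C2' is α to a ketone and must survive base-mediated diazo transfer. The ketene is fully substituted and hindered, and the carbamate carbonyl can trap it. The step needs photochemistry and a volatile alkyne. Carbamate removal (acid, now on the electron-rich ring), N-methylation and O-dealkylation still follow.
- Comparison: on structure it builds the arene last, where the chosen plan builds the piperidine last. On mechanism it is a pericyclic cascade with built-in regiocontrol against two catalytic steps of established scope. On step economy it is about equal (some three operations to A2, the key step, three more), with more sensitive intermediates.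

Alternative 2: The cut is N1'–C2', with C2' as the carbinol carbon of the racemic carbamate alcohol A5.
- Key step: a bulky binaphthol-derived chiral phosphoric acid dehydrates A5 to an ortho-quinone methide held as a chiral ion pair. The carbamate nitrogen adds to C2' (6-exo-trig) and both enantiomers of A5 converge on A6.
- In favour: the ionisation that threatens the chosen route becomes the stereodetermining event. A5 needs no enantioselective step. A6 is a carbamate and configurationally more robust than 10, which is better on that point. There is no precious metal and no alkene to reduce.
- Against: selectivity depends on how tightly a highly stabilised, dimethoxy-substituted quinone methide is held by the phosphate, with a methoxy group crowding the exocyclic carbon. The carbamate N–H is a weak nucleophile, so proton loss from C3' to a styrene can compete. The same acid can re-ionise A6. A hydride reduction of the carbamate to N-methyl is needed before any ketone is present, and it leads to the phenol of 11, where the lability of C2' returns.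
- Comparison: on structure it makes the same 2-arylpiperidine. On mechanism it asks one catalyst to create C2' and close the ring together, where the chosen plan separates the two tasks (steps 1 and 3); that is more elegant but a larger extrapolation. On step economy it is equal (about two steps to A5 from 1, the key step, the reduction, then the same end game).

Alternative 3: The cuts are C5'–C6' and N1'–C6'; C6' comes from carbon monoxide A8 and the precursor is the secondary homoallylic amine A7.
- Key step: a rhodium carbonyl catalyst with a wide-bite-angle diphosphine hydroformylates the terminal carbon. The aldehyde condenses with the N–H and the cyclic iminium/enamine is hydrogenated to A9.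
- In favour: it is the most atom-economic closure. The ring is formed saturated, so no separate alkene reduction is needed, and C2' is never allylic. On ring-forming step count, on allylic ionisation and on alkene migration it is better than the chosen plan. A9 is the phenol of 11 and would join the chosen route by acetylation.
- Against: A7 as one enantiomer has no three-component catalytic access as direct as step 1; an auxiliary-controlled allylation of an imine of 1 followed by N-methylation would cost three to four steps. The key step runs hot and under pressure on a free ortho-phenol beside a protonatable amine, the conditions under which the retro-Mannich path at C2' is most likely. Chelation-directed branched hydroformylation would give a methylpyrrolidine. Secondary amines and phenols slow the catalyst.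
- Comparison: on structure it delivers the same piperidine without the alkene detour. On mechanism it is a carbonylative cascade against metathesis plus hydrogenation. On step economy it is better after A7 and worse before it, so overall about equal, with more thermal stress on C2'.

Key step: step 3

Remarks before the steps:
- Assumption: the (R)-enantiomer of 3,3'-dibromo-1,1'-bi-2-naphthol is taken to induce R at C2'. If the sense on this substrate is the opposite, the (S)-diol is used and nothing else changes.
- Design points: 3 is the dibutyl ester, because it exchanges alkoxide with the diol catalyst. The phenol oxygen is carried through steps 3 and 4 as its acetate, which is a change of protecting group only; the bond formed in step 3 and the carbon–nitrogen skeletons of its precursor 7 and product 10 are unchanged.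
- The descriptor R holds for 5, 7–12 and 14–16, since N1' > aryl carbon > C3' > H applies in each.

## Route

Step 1
Reactants: 1 2-hydroxy-4,6-dimethoxybenzaldehyde; 2 N-methylbut-3-en-1-amine; 3 dibutyl vinylboronate
Product: 5 (R)-2-{1-[but-3-en-1-yl(methyl)amino]prop-2-en-1-yl}-3,5-dimethoxyphenol, via iminium phenoxide 4 (not isolated)
Conditions: 2 (1.2 equiv), 3 (1.5 equiv), (R)-3,3'-Br2-BINOL (15 mol %), 4 Å MS, PhMe, 0 °C → rt; aqueous work-up
Reagents that add atoms: none
Why: Asymmetric Petasis borono-Mannich reaction of a salicylaldehyde, a secondary amine and an alkenylboronic ester under chiral diol catalysis; 1 and 2 condense to the iminium phenoxide 4, the binaphthol replaces a butoxy group on boron, the phenoxide oxygen binds the boron, and the vinyl group passes from this chiral boronate to one face of the iminium carbon, which sets C2' as R. The dibutyl ester is chosen because it exchanges alkoxide with the diol readily, which a pinacol ester does not.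

Step 2
Reactants: 5 (R)-2-{1-[but-3-en-1-yl(methyl)amino]prop-2-en-1-yl}-3,5-dimethoxyphenol; 6 acetic anhydride
Product: 7 (R)-2-{1-[but-3-en-1-yl(methyl)amino]prop-2-en-1-yl}-3,5-dimethoxyphenyl acetate
Conditions: 6 (1.2 equiv), Et3N, DMAP (5 mol %), CH2Cl2, 0 °C, directly after step 1
Reagents that add atoms: none
Why: DMAP-catalysed O-acylation of a phenol; the tertiary amine cannot be acylated. The ester closes the ortho-quinone methide path at C2' before any acid is used, and it is the acetyl source for step 5.

Step 3
Reactants: 7 (R)-2-{1-[but-3-en-1-yl(methyl)amino]prop-2-en-1-yl}-3,5-dimethoxyphenyl acetate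
Product: 10 (R)-3,5-dimethoxy-2-(1-methyl-1,2,5,6-tetrahydropyridin-2-yl)phenyl acetate, via diene ammonium tosylate 8 (not isolated), via cyclic ammonium tosylate 9 (not isolated)
Conditions: TsOH·H2O (1.05 equiv), CH2Cl2, rt; second-generation Grubbs catalyst RuCl2(=CHPh)(H2IMes)(PCy3) (5 mol %), 1,4-benzoquinone (10 mol %), CH2Cl2 (0.01 M), 40 °C, Ar stream; then cold aq. NaHCO3
Reagents that add atoms: none
Why: Ring-closing olefin metathesis of an amine-bearing 1,7-diene run on its ammonium salt 8, the known way to keep a basic nitrogen off the ruthenium centre. The catalyst benzylidene should first exchange with the unhindered but-3-enyl terminus, and the resulting alkylidene then adds across the C2' vinyl group through a ruthenacyclobutane whose cycloreversion forms C3'=C4' and passes on a methylidene that leaves as ethene. The six-membered ring is thus closed by an intramolecular alkene–alkylidene [2+2]/retro-[2+2] sequence; the ring alkene is necessarily Z, and ethene loss together with high dilution favours closure over oligomerisation. No stereocentre is formed; C2', set in step 1, is not a reacting atom. The step needs chemoselective initiation, which the steric difference between the two alkenes provides. It needs freedom from ruthenium hydride alkene migration toward C2', for which the acidic medium, the benzoquinone and the low temperature are used. It also needs an intact protonated allylic, benzylic C2'–N1' bond, which the acetate (a weak donor, no quinone methide path), the non-nucleophilic sulfonate and the 40 °C limit are meant to secure.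

Step 4
Reactants: 10 (R)-3,5-dimethoxy-2-(1-methyl-1,2,5,6-tetrahydropyridin-2-yl)phenyl acetate
Product: 11 (R)-3,5-dimethoxy-2-(1-methylpiperidin-2-yl)phenyl acetate
Conditions: H2 (1 atm), PtO2 (5 mol %), EtOAc, rt
Reagents that add atoms: none
Why: Heterogeneous hydrogenation of a cis-disubstituted ring alkene. Platinum and the neutral amine are chosen because they cause less allylic C–N hydrogenolysis and less double-bond migration toward C2' than palladium or the ammonium salt; C2' is not touched.

Step 5
Reactants: 11 (R)-3,5-dimethoxy-2-(1-methylpiperidin-2-yl)phenyl acetate
Product: 12 (R)-1-[2-hydroxy-4,6-dimethoxy-3-(1-methylpiperidin-2-yl)phenyl]ethan-1-one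
Conditions: BF3·OEt2 (5 equiv), ClCH2CH2Cl, 60 °C (lowest temperature that gives turnover); aqueous work-up
Reagents that add atoms: none
Why: Lewis acid-promoted Fries rearrangement: the acetyl group moves from oxygen to the only free ortho carbon, which is also para to a methoxy group, and the internally hydrogen-bonded ortho-hydroxy ketone is the favoured product over the twisted ketone between the two methoxy groups. This makes the C4a–C4 bond of the flavone and frees the phenol that becomes O1.

Step 6
Reactants: 12 (R)-1-[2-hydroxy-4,6-dimethoxy-3-(1-methylpiperidin-2-yl)phenyl]ethan-1-one; 13 benzoyl chloride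
Product: 15 (R)-5,7-dimethoxy-8-(1-methylpiperidin-2-yl)-2-phenyl-4H-chromen-4-one, via 1,3-diketone 14 (not isolated)
Conditions: LiN(SiMe3)2 (3.5 equiv), THF, −78 → −20 °C; 13 (1.05 equiv), −78 °C → rt; AcOH, THF evaporated; AcOH, conc. HCl, 60 °C
Reagents that add atoms: none
Why: Claisen-type C-benzoylation of the lithium phenoxide–enolate dianion gives the 1,3-diketone 14 (an O-benzoate, if formed, would reach the same diketone by Baker–Venkataraman acyl shift), and acid then closes the pyranone by addition of the phenol to the benzoyl carbonyl and loss of water. The only free phenol is the one next to the piperidine, so the heterocycle can only end up on C8.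

Step 7
Reactants: 15 (R)-5,7-dimethoxy-8-(1-methylpiperidin-2-yl)-2-phenyl-4H-chromen-4-one
Product: 16 (R)-5,7-dihydroxy-8-(1-methylpiperidin-2-yl)-2-phenyl-4H-chromen-4-one
Conditions: BBr3 (6 equiv), CH2Cl2, −78 °C → rt; then MeOH, H2O (pH 7–8)
Reagents that add atoms: none
Why: Lewis acid cleavage of aryl methyl ethers: boron binds the ether oxygen and bromide attacks the methyl group; the C5 ether, chelated to the C4 carbonyl, should go first and the C7 ether follow at room temperature. Hot protic acid is avoided so that neither C2' nor the C8 placement is put at risk.

## Compound list

1 | 2-hydroxy-4,6-dimethoxybenzaldehyde | COc1cc(O)c(C=O)c(OC)c1 | starting material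
2 | N-methylbut-3-en-1-amine | CNCCC=C | starting material
3 | dibutyl vinylboronate (dibutyl ethenylboronate) | C=CB(OCCCC)OCCCC | starting material
4 | 2-{[but-3-en-1-yl(methyl)iminio]methyl}-3,5-dimethoxyphenolate | C=CCC[N+](C)=Cc1c([O-])cc(OC)cc1OC | intermediate (not isolated)
5 | (R)-2-{1-[but-3-en-1-yl(methyl)amino]prop-2-en-1-yl}-3,5-dimethoxyphenol | C=C[C@@H](N(C)CCC=C)c1c(O)cc(OC)cc1OC | intermediate
6 | acetic anhydride | CC(=O)OC(C)=O | starting material
7 | (R)-2-{1-[but-3-en-1-yl(methyl)amino]prop-2-en-1-yl}-3,5-dimethoxyphenyl acetate | C=C[C@@H](N(C)CCC=C)c1c(OC(C)=O)cc(OC)cc1OC | intermediate
8 | (R)-N-[1-(2-acetoxy-4,6-dimethoxyphenyl)prop-2-en-1-yl]-N-methylbut-3-en-1-aminium 4-methylbenzenesulfonate | C=C[C@@H]([NH+](C)CCC=C)c1c(OC(C)=O)cc(OC)cc1OC.Cc1ccc(cc1)S(=O)(=O)[O-] | intermediate (not isolated)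
9 | (R)-2-(2-acetoxy-4,6-dimethoxyphenyl)-1-methyl-1,2,5,6-tetrahydropyridin-1-ium 4-methylbenzenesulfonate | C[NH+]1CCC=C[C@@H]1c1c(OC(C)=O)cc(OC)cc1OC.Cc1ccc(cc1)S(=O)(=O)[O-] | intermediate (not isolated)
10 | (R)-3,5-dimethoxy-2-(1-methyl-1,2,5,6-tetrahydropyridin-2-yl)phenyl acetate | CN1CCC=C[C@@H]1c1c(OC(C)=O)cc(OC)cc1OC | intermediate
11 | (R)-3,5-dimethoxy-2-(1-methylpiperidin-2-yl)phenyl acetate | CN1CCCC[C@@H]1c1c(OC(C)=O)cc(OC)cc1OC | intermediate
12 | (R)-1-[2-hydroxy-4,6-dimethoxy-3-(1-methylpiperidin-2-yl)phenyl]ethan-1-one | CN1CCCC[C@@H]1c1c(O)c(C(C)=O)c(OC)cc1OC | intermediate
13 | benzoyl chloride | O=C(Cl)c1ccccc1 | starting material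
14 | (R)-1-[2-hydroxy-4,6-dimethoxy-3-(1-methylpiperidin-2-yl)phenyl]-3-phenylpropane-1,3-dione | CN1CCCC[C@@H]1c1c(O)c(C(=O)CC(=O)c2ccccc2)c(OC)cc1OC | intermediate (not isolated)
15 | (R)-5,7-dimethoxy-8-(1-methylpiperidin-2-yl)-2-phenyl-4H-chromen-4-one | CN1CCCC[C@@H]1c1c(OC)cc(OC)c2c(=O)cc(-c3ccccc3)oc12 | intermediate
16 | (R)-5,7-dihydroxy-8-(1-methylpiperidin-2-yl)-2-phenyl-4H-chromen-4-one | CN1CCCC[C@@H]1c1c(O)cc(O)c2c(=O)cc(-c3ccccc3)oc12 | target

## Step count and risk

Total step count: 7. Longest linear sequence: 7 steps (1 → 5 → 7 → 10 → 11 → 12 → 15 → 16); 2, 3, 6 and 13 enter as purchased components.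

Least certain steps:

Step 3 (key step). Three processes are most likely to spoil it. Traces of free amine can decompose the catalyst to ruthenium hydrides, which move the butenyl double bond inward (ring contraction on closure) or move the new double bond to C2' (loss of the stereocentre). The protonated C2'–N1' bond is allylic and benzylic to an electron-rich ring and may heterolyse, giving loss of configuration or 1,3-transposition of the amine. Closure onto the hindered vinyl group may be slow. The fallback gives up metathesis and closes the ring at N1'–C6' by alkylation; it sets out from 1 and comes back at 11.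
- 1 is condensed with enantiopure 2-methylpropane-2-sulfinamide (Ti(OEt)4, THF) to the N-sulfinyl imine F1.
- Cl(CH2)4MgBr (excess, to allow for the phenol; CH2Cl2/THF, −48 °C) should add through the usual six-membered magnesium chelate to give the chloroalkyl sulfinamide F2 with C2' as R. The auxiliary enantiomer is chosen to deliver this configuration, bearing in mind that the phenoxide may reverse the usual sense of addition.
- HCl in MeOH at 0 °C removes the sulfinyl group, and K2CO3 with catalytic NaI in MeCN closes the ring to the secondary piperidine F3.
- Reductive methylation (aqueous CH2O, NaBH(OAc)3) gives the N-methylpiperidine phenol F4 (the same compound as A9), and acetylation as in step 2 gives 11.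

Step 5. The Lewis acid on nitrogen may assist heterolysis of C2'–N1', so that reversible ring opening to a benzylic cation erodes the configuration or proton loss from C3' opens the ring for good; acyl transfer to the carbon between the two methoxy groups is a lesser risk. The fallback replaces the acid-promoted acyl shift by a base-mediated ortho-formylation; it sets out from 11 and comes back at 12.
- K2CO3 in MeOH at 0 °C cleaves the acetate to the N-methylpiperidine phenol F4.
- MgCl2, Et3N and paraformaldehyde in MeCN (about 70 °C) formylate the magnesium phenoxide at the only free ortho position to give the salicylaldehyde F5.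
- MeMgBr in THF gives the secondary carbinol F6 (both carbinol epimers).
- MnO2 in CH2Cl2 oxidises F6 to 12.

Step 1. The iminium from a doubly ortho-substituted, electron-rich aldehyde is a weak electrophile, so vinyl transfer may be slow and an uncatalysed background reaction may lower the facial selectivity; the product can also lose configuration on standing. The fallback separates bond formation from stereocontrol; it sets out from 1 and comes back at 5.
- 1, 2 and 3 are combined without the chiral diol in hexafluoropropan-2-ol at room temperature, which should give the racemic amine F7.
- Preparative chromatography on a chiral stationary phase (amylose carbamate phase, CO2/MeOH with a trace of Et2NH) separates 5 from its enantiomer F8.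
- 5 is acetylated at once as in step 2.

Step 7. Cleavage of the C7 ether may stall once the C5 phenol is bound to boron, and forcing it with more Lewis acid or time exposes the newly freed C7 phenol, ortho to C2', to acid-assisted ionisation. The fallback splits the task into two orthogonal cleavages; it sets out from 15 and comes back at 16.
- BCl3 (CH2Cl2, −78 → 0 °C) should remove only the chelated C5 methyl group and give the 5-hydroxy-7-methoxyflavone F9.
- The remaining ether is cleaved by nucleophilic attack on the methyl group with NaSEt in DMF at about 100 °C, under basic conditions in which the nitrogen is not protonated.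

## Further compounds

F1 | step 3 | (E)-N-(2-hydroxy-4,6-dimethoxybenzylidene)-2-methylpropane-2-sulfinamide (auxiliary drawn without its configuration here and in F2) | CC(C)(C)S(=O)/N=C/c1c(O)cc(OC)cc1OC
F2 | step 3 | N-[(R)-5-chloro-1-(2-hydroxy-4,6-dimethoxyphenyl)pentyl]-2-methylpropane-2-sulfinamide | CC(C)(C)S(=O)N[C@H](CCCCCl)c1c(O)cc(OC)cc1OC
F3 | step 3 | (R)-3,5-dimethoxy-2-(piperidin-2-yl)phenol | N1CCCC[C@@H]1c1c(O)cc(OC)cc1OC
F4 | step 3 | (R)-3,5-dimethoxy-2-(1-methylpiperidin-2-yl)phenol | CN1CCCC[C@@H]1c1c(O)cc(OC)cc1OC
F5 | step 5 | (R)-2-hydroxy-4,6-dimethoxy-3-(1-methylpiperidin-2-yl)benzaldehyde | CN1CCCC[C@@H]1c1c(O)c(C=O)c(OC)cc1OC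
F6 | step 5 | 1-{2-hydroxy-4,6-dimethoxy-3-[(R)-1-methylpiperidin-2-yl]phenyl}ethan-1-ol (both carbinol epimers) | CN1CCCC[C@@H]1c1c(O)c(C(C)O)c(OC)cc1OC
F7 | step 1 | racemic 2-{1-[but-3-en-1-yl(methyl)amino]prop-2-en-1-yl}-3,5-dimethoxyphenol | C=CC(N(C)CCC=C)c1c(O)cc(OC)cc1OC
F8 | step 1 | (S)-2-{1-[but-3-en-1-yl(methyl)amino]prop-2-en-1-yl}-3,5-dimethoxyphenol | C=C[C@H](N(C)CCC=C)c1c(O)cc(OC)cc1OC
F9 | step 7 | (R)-5-hydroxy-7-methoxy-8-(1-methylpiperidin-2-yl)-2-phenyl-4H-chromen-4-one | CN1CCCC[C@@H]1c1c(OC)cc(O)c2c(=O)cc(-c3ccccc3)oc12
A1 | alternative 1 | (R)-1-(tert-butoxycarbonyl)piperidine-2-carboxylic acid | CC(C)(C)OC(=O)N1CCCC[C@@H]1C(=O)O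
A2 | alternative 1 | tert-butyl (R)-2-[2-diazo-2-(4-oxo-6-phenyl-4H-pyran-2-yl)acetyl]piperidine-1-carboxylate | CC(C)(C)OC(=O)N1CCCC[C@@H]1C(=O)C(=[N+]=[N-])c1cc(=O)cc(-c2ccccc2)o1
A3 | alternative 1 | ethoxyacetylene | C#COCC
A4 | alternative 1 | tert-butyl (R)-2-(7-ethoxy-5-hydroxy-4-oxo-2-phenyl-4H-chromen-8-yl)piperidine-1-carboxylate | CC(C)(C)OC(=O)N1CCCC[C@@H]1c1c(OCC)cc(O)c2c(=O)cc(-c3ccccc3)oc12
A5 | alternative 2 | racemic methyl [5-hydroxy-5-(2-hydroxy-4,6-dimethoxyphenyl)pentyl]carbamate | COC(=O)NCCCCC(O)c1c(O)cc(OC)cc1OC
A6 | alternative 2 | methyl (R)-2-(2-hydroxy-4,6-dimethoxyphenyl)piperidine-1-carboxylate | COC(=O)N1CCCC[C@@H]1c1c(O)cc(OC)cc1OC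
A7 | alternative 3 | (R)-3,5-dimethoxy-2-[1-(methylamino)but-3-en-1-yl]phenol | C=CC[C@@H](NC)c1c(O)cc(OC)cc1OC
A8 | alternative 3 | carbon monoxide | [C-]#[O+]
A9 | alternative 3 | (R)-3,5-dimethoxy-2-(1-methylpiperidin-2-yl)phenol | CN1CCCC[C@@H]1c1c(O)cc(OC)cc1OC
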